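21.9 % of the substrate charge shows as neither substrate nor product on the west plateau, beside 33.8 % substrate and 44.3 % product. Catalyst cannot hold that gap, since its 0.69 mM is less than the gap.

| setting | west | north-east | epsilon | delta |
|---|---|---|---|---|
| substrate | 0.10 M | 0.10 M | 0.10 M | 0.10 M |
| reagent | 0.045 M (fed, over 20 h) | 0.11 M (fed, over 20 h) | 0.0600 M (fed, over 20 h) | 0.120 M (fed, over 20 h) |
| free catalyst | 0.69 mM | 0.69 mM | 0.69 mM | 0.69 mM |
| remark | run made earlier | run made earlier |  |  |
| time |  |  | 10 d | 10 d |

| run | time / d | substrate / % | product / % |
|---|---|---|---|
| west | 2.50 | 37.4 | 41.6 |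
| west | 5.00 | 33.9 | 44.4 |
| west | 8.00 | 33.7 | 44.5 |
| west | 10.0 | 33.8 | 44.1 |
| north-east | 2.50 | 4.2 | 87.2 |
| north-east | 5.00 | 0 | 100.3 |
| north-east | 8.00 | 0 | 100.1 |
| north-east | 10.0 | 0 | 99.8 |

(each reading ± 0.3 percentage points)

- the numbers in the tables scatter with a standard deviation of 0.3 percentage points
- what has gone from substrate into another species counts as reacted, even if it can come back

- part of the substrate that has reacted at the end, epsilon
- part of the substrate that has reacted at the end, delta
- what raising the concentration of reagent from its lowest to its highest value here does to the part of the substrate that has reacted (changes below 5 percentage points count as none) (it falls / it rises / no change)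

Treat the gap as idle adduct: substrate bound reversibly to a released group that each product leaves behind, at equilibrium throughout. West gives 2.88 for adduct share over substrate share times unbound released-group share (product less adduct), all as fractions of the substrate charge: the binding quotient. North-east at 2.50 d, with a gap of 8.60 %, reads 2.61, while its plain adduct-to-substrate ratio is 2.05 against 0.648 in west.

In epsilon, reagent is the limiting reagent, so expect product p of 60.0 %. Solve the quotient for adduct a, with substrate as the charge less p and a: a is 21.1 %, so my reckoning finds 81.1 % reacted when you arrive. Delta holds more reagent than north-east, which read 0 % substrate at 5.00 d, so expect 100 % there.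

The forecast, taking the gap as “a plateau equilibrium” with ratio 0.64, gave 75 % for epsilon, lower than mine, 100 % for delta, and for the trend: it rises.

Epsilon gave 80.0 % and delta 100 %; from lowest to highest reagent, it rises, by 20 percentage points.

    substrate + free catalyst → catalyst intermediate A (k = 4160 M⁻¹ h⁻¹)
    catalyst intermediate A → catalyst intermediate B (k = 6.46 h⁻¹)
    reagent + catalyst intermediate B → catalyst intermediate C (k = 99.2 M⁻¹ h⁻¹)
    catalyst intermediate C ⇌ released group + catalyst intermediate D (K = 0.0250 M, k = 113 h⁻¹)
    catalyst intermediate D → free catalyst + product (k = 37.0 h⁻¹)
    substrate + released group ⇌ idle adduct, settled at all times (K = 23.8 M⁻¹)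

Take the neighbouring flask, epsilon with 0.25 M of substrate. The quotient counts fractions of the charge, so scale it with the substrate charge to 7.20, and p becomes 24.0 %. The same solution gives adduct 19.3 %, hence 43.3 % reacted. That neighbouring flask ended at 42.8 % reacted, with substrate 57.2 %, product 24.0 % and idle adduct 18.5 %.

The readings were computed with constants of no real substance, and the scatter is random.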